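**Strategy**

The target is disconnected at the four C–CH3 bonds of its two Ar–C–C–C(CH3)2–O units, each of which hangs on a ring carbon next to a phenolic oxygen: C6/O7 of ring A (open carbinol chain) and C5'/O4' of ring B (C2'' of the pyran). Both are therefore lactones in disguise. One treatment with excess methyl organometallic opens a ring A dihydrocoumarin and a ring B coumarin on a preformed isoflavone, delivering both dimethylcarbinols and both phenols; the Z-allylic carbinol then closes to the chromene. The precursor is the 5-hydroxyisoflavone bis-lactone with O2' masked as a tetrahydropyranyl acetal, so that no phenoxide para to C5' deactivates the coumarin carbonyl.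

Key step: step 10

**Remarks on the chemistry (assumptions and design corrections)**

- Numbering: isoflavone numbering is used (O1, C2–C4, C4a, C5–C8, C8a for rings C and A; C1'–C6' for ring B; O1'', C2'', C3'', C4'' for the pyran on ring B, with C2'' carrying the two methyl groups and C4'' bonded to C5').
- O2' must not be a free hydroxyl in the key step. C2' is para to C5', so a 2'-phenoxide would be conjugated through C5'–C4''=C3'' with the coumarin carbonyl and would switch it off. Only the 5-oxide, which deactivates the chromone, is wanted. The bis-lactone diphenol 19 is therefore converted into its 2'-O-tetrahydropyranyl ether 21, and the acetal is lost in the final acid step, so no separate deprotection is needed.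
- Ring B is introduced as a preformed 7-methoxycoumarin boronate and joined to a 3-iodochromone by Suzuki coupling. A deoxybenzoin with a free hydroxyl ortho to the benzylic CH2 would be prone to cyclodehydration to a 2-arylbenzofuran, and an o-hydroxyphenylacetic acid closes to a benzofuranone in strong acid.
- Assumption: the ring A lactone of 19 is drawn through O7. Any isomer closed through O5 would give the same product in step 10.
- The target has no stereocentre. Compounds 21, 23 and 24 are racemic at the acetal carbon of the tetrahydropyranyl group. The only geometric element that matters is the Z double bond of 24, which comes from the coumarin ring.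

**Route**

Step 1
Reactants: 1 4-hydroxy-2,6-dimethoxybenzaldehyde; 2 methyl (triphenylphosphoranylidene)acetate
Product: 3 methyl (E)-3-(4-hydroxy-2,6-dimethoxyphenyl)prop-2-enoate
Conditions: 2 (1.5 equiv), toluene, 110 °C
Reagents that add atoms: methyl (triphenylphosphoranylidene)acetate, COC(=O)C=P(c1ccccc1)(c1ccccc1)c1ccccc1
Why: Wittig olefination with a stabilised ylide, which is too weakly basic to be quenched by the phenol, should give mainly the E cinnamate, whose geometry is irrelevant because the double bond is hydrogenated in step 2.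

Step 2
Reactants: 3 methyl (E)-3-(4-hydroxy-2,6-dimethoxyphenyl)prop-2-enoate
Product: 4 methyl 3-(4-hydroxy-2,6-dimethoxyphenyl)propanoate
Conditions: H2 (1 atm), 10% Pd/C, MeOH, rt
Reagents that add atoms: none
Why: Heterogeneous catalytic hydrogenation saturates the cinnamate C=C bond while the arene, the ester and the aryl ethers are left alone.

Step 3
Reactants: 4 methyl 3-(4-hydroxy-2,6-dimethoxyphenyl)propanoate; 5 acetic anhydride
Product: 6 methyl 3-(3-acetyl-4-hydroxy-2,6-dimethoxyphenyl)propanoate
Conditions: Ac2O (2 equiv), BF3·OEt2, 80 °C; aq. NaOAc work-up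
Reagents that add atoms: acetic anhydride, CC(=O)OC(C)=O
Why: Friedel–Crafts acetylation of an activated phenol (O-acetylation followed by BF3-promoted Fries shift) places the acetyl group ortho to the hydroxyl, and since the two open ring positions are equivalent only one regioisomer can form.

Step 4
Reactants: 6 methyl 3-(3-acetyl-4-hydroxy-2,6-dimethoxyphenyl)propanoate; 7 N,N-dimethylformamide dimethyl acetal; 8 iodine
Product: 10 methyl 3-(3-iodo-5,7-dimethoxy-4-oxo-4H-chromen-6-yl)propanoate, via aryl enaminone 9 (not isolated)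
Conditions: DMF-DMA (3 equiv), toluene, 95 °C; evaporate; I2 (1.5 equiv), CHCl3, rt; aq. Na2S2O3 wash
Reagents that add atoms: N,N-dimethylformamide dimethyl acetal, COC(OC)N(C)C; iodine, II
Why: Condensation of the aryl methyl ketone with the formamide acetal gives the enaminone, which iodine converts by α-iodination, attack of the phenol on the β-carbon and loss of dimethylamine into the 3-iodochromone (iodocyclisation of 2-hydroxyaryl enaminones), the single free hydroxyl fixing the ring fusion so that the propanoate ends up at C6 between the two methoxy groups.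

Step 5
Reactants: 11 5-bromo-2-hydroxy-4-methoxybenzaldehyde; 12 ethyl (triphenylphosphoranylidene)acetate
Product: 14 6-bromo-7-methoxy-2H-chromen-2-one, via ethyl 5-bromo-2-hydroxy-4-methoxycinnamate 13 (not isolated)
Conditions: 12 (1.2 equiv), N,N-diethylaniline, reflux
Reagents that add atoms: ethyl (triphenylphosphoranylidene)acetate, CCOC(=O)C=P(c1ccccc1)(c1ccccc1)c1ccccc1
Why: Wittig olefination of the salicylaldehyde is followed in the same hot solution by E/Z isomerisation of the cinnamate and lactonisation with loss of ethanol, the established one-pot coumarin synthesis from o-hydroxybenzaldehydes.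

Step 6
Reactants: 14 6-bromo-7-methoxy-2H-chromen-2-one; 15 bis(pinacolato)diboron
Product: 16 7-methoxy-6-(4,4,5,5-tetramethyl-1,3,2-dioxaborolan-2-yl)-2H-chromen-2-one
Conditions: B2pin2 (1.2 equiv), PdCl2(dppf) (3 mol%), KOAc (3 equiv), 1,4-dioxane, 90 °C
Reagents that add atoms: bis(pinacolato)diboron, CC1(C)OB(OC1(C)C)B1OC(C)(C)C(C)(C)O1
Why: Miyaura borylation of the aryl bromide proceeds by oxidative addition, acetate-assisted transmetalation with the diboron reagent and reductive elimination, and the weak base KOAc leaves the coumarin lactone closed.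

Step 7
Reactants: 10 methyl 3-(3-iodo-5,7-dimethoxy-4-oxo-4H-chromen-6-yl)propanoate; 16 7-methoxy-6-(4,4,5,5-tetramethyl-1,3,2-dioxaborolan-2-yl)-2H-chromen-2-one
Product: 17 methyl 3-[5,7-dimethoxy-3-(7-methoxy-2-oxo-2H-chromen-6-yl)-4-oxo-4H-chromen-6-yl]propanoate
Conditions: 16 (1.2 equiv), PdCl2(dppf) (5 mol%), K2CO3 (2.5 equiv), 1,4-dioxane/H2O 10:1, 80 °C
Reagents that add atoms: none
Why: Suzuki–Miyaura coupling of a 3-iodochromone with an arylboronate is the standard way to forge the C3–C1' bond of isoflavones, and the mild carbonate base at 80 °C should be tolerated by the pyranone, the coumarin and the methyl ester.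

Step 8
Reactants: 17 methyl 3-[5,7-dimethoxy-3-(7-methoxy-2-oxo-2H-chromen-6-yl)-4-oxo-4H-chromen-6-yl]propanoate
Product: 19 5-hydroxy-7-(7-hydroxy-2-oxo-2H-chromen-6-yl)-3,4-dihydro-2H,6H-pyrano[3,2-g]chromene-2,6-dione, via trihydroxy methyl ester 18 (not isolated)
Conditions: BBr3 (10 equiv), CH2Cl2, −78 °C to rt; H2O quench; then TsOH·H2O (10 mol%), 1,4-dioxane, 100 °C
Reagents that add atoms: none
Why: BBr3 cleaves the three aryl methyl ethers by bromide attack on the O-methyl groups of their boron complexes, and acid then drives transesterification of the propanoate onto the neighbouring 7-OH, which is preferred over 5-OH because the latter stays hydrogen-bonded to the C4 carbonyl; coumarin and chromone rings are stable to these conditions.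

Step 9
Reactants: 19 5-hydroxy-7-(7-hydroxy-2-oxo-2H-chromen-6-yl)-3,4-dihydro-2H,6H-pyrano[3,2-g]chromene-2,6-dione; 20 3,4-dihydro-2H-pyran
Product: 21 5-hydroxy-7-[2-oxo-7-(oxan-2-yloxy)-2H-chromen-6-yl]-3,4-dihydro-2H,6H-pyrano[3,2-g]chromene-2,6-dione (racemic at the acetal carbon)
Conditions: DHP (3 equiv), pyridinium p-toluenesulfonate (0.1 equiv), THF/CH2Cl2, 40 °C
Reagents that add atoms: 3,4-dihydro-2H-pyran, C1=COCCC1
Why: Acid-catalysed addition of a phenol to the enol ether (tetrahydropyranylation) should occur only at the free 2'-OH, since the 5-OH is tied up in its hydrogen bond to C4=O, and the new acetal carbon is formed as a racemate that is removed again in step 11.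

Step 10
Reactants: 21 5-hydroxy-7-[2-oxo-7-(oxan-2-yloxy)-2H-chromen-6-yl]-3,4-dihydro-2H,6H-pyrano[3,2-g]chromene-2,6-dione; 22 methylmagnesium bromide
Product: 24 5,7-dihydroxy-3-{4-hydroxy-5-[(Z)-3-hydroxy-3-methylbut-1-en-1-yl]-2-(oxan-2-yloxy)phenyl}-6-(3-hydroxy-3-methylbutyl)-4H-chromen-4-one, via ring A carbinol coumarin 23 (not isolated)
Conditions: anhydrous CeCl3 (10 equiv), MeMgBr (10 equiv, 3 M in Et2O), THF, −78 °C to 0 °C; cold sat. aq. NH4Cl quench
Reagents that add atoms: methylmagnesium bromide, C[Mg]Br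
Why: The first equivalent of reagent deprotonates 5-OH, and the methylcerium species generated from MeMgBr and CeCl3 then attacks each lactone carbonyl; the tetrahedral alkoxides collapse with loss of the aryloxide (O7 on ring A, O4' on ring B) to methyl ketones, which are more electrophilic than the esters they come from and take the second methyl group at once, the saturated aryl ester of ring A reacting first (compound 23). The closest known reactions are the conversion of dihydrocoumarins into 2-(3-hydroxy-3-methylbutyl)phenols and of 7-alkoxycoumarins into (Z)-2-(3-hydroxy-3-methylbut-1-enyl)phenols by excess methyl Grignard or methyllithium reagents. No ring is closed and no stereocentre is formed; the Z geometry of the new allylic carbinol is inherited from the cis C3''=C4'' bond that was held in the coumarin ring, and low temperature keeps the open enone from isomerising before the second addition. The selectivity required is 1,2-addition at the two ester carbonyls over attack at C2 or C4 of the chromone and over conjugate addition at C4'' of the coumarin. The chromone is shielded by its 5-oxide, joined by the 7-oxide once ring A has opened, which make the pyranone an electron-rich vinylogous carboxylate, and the weakly basic, oxophilic organocerium reagent favours carbonyl addition over conjugate addition and enolisation. The acetal on O2' keeps that oxygen neutral, so that no phenoxide para to C5' feeds electron density into the coumarin carbonyl, and it is inert to the organometallic reagent.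

Step 11
Reactants: 24 5,7-dihydroxy-3-{4-hydroxy-5-[(Z)-3-hydroxy-3-methylbut-1-en-1-yl]-2-(oxan-2-yloxy)phenyl}-6-(3-hydroxy-3-methylbutyl)-4H-chromen-4-one
Product: 25 5,7-dihydroxy-6-(3-hydroxy-3-methylbutyl)-3-(7-hydroxy-2,2-dimethyl-2H-chromen-6-yl)-4H-chromen-4-one (CNP0113306.0)
Conditions: pyridinium p-toluenesulfonate (0.2 equiv), EtOH, 50 °C
Reagents that add atoms: none
Why: The Z-allylic tertiary carbinol ionises under mild acid to a cation stabilised by the electron-rich ring B and is trapped by the adjacent 4'-OH to close the 2,2-dimethyl-2H-chromene (cyclodehydration), the same acid transfers the tetrahydropyranyl group to ethanol, and the saturated carbinol on ring A, which cannot form a stabilised cation, should stay intact.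

**Compound list**

1 | 4-hydroxy-2,6-dimethoxybenzaldehyde | COc1cc(O)cc(OC)c1C=O | starting material
2 | methyl (triphenylphosphoranylidene)acetate | COC(=O)C=P(c1ccccc1)(c1ccccc1)c1ccccc1 | starting material
3 | methyl (E)-3-(4-hydroxy-2,6-dimethoxyphenyl)prop-2-enoate | COC(=O)/C=C/c1c(OC)cc(O)cc1OC | intermediate
4 | methyl 3-(4-hydroxy-2,6-dimethoxyphenyl)propanoate | COC(=O)CCc1c(OC)cc(O)cc1OC | intermediate
5 | acetic anhydride | CC(=O)OC(C)=O | starting material
6 | methyl 3-(3-acetyl-4-hydroxy-2,6-dimethoxyphenyl)propanoate | COC(=O)CCc1c(OC)cc(O)c(C(C)=O)c1OC | intermediate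
7 | N,N-dimethylformamide dimethyl acetal | COC(OC)N(C)C | starting material
8 | iodine | II | starting material
9 | methyl 3-{3-[(E)-3-(dimethylamino)prop-2-enoyl]-4-hydroxy-2,6-dimethoxyphenyl}propanoate (aryl enaminone, not isolated) | COC(=O)CCc1c(OC)cc(O)c(C(=O)/C=C/N(C)C)c1OC | intermediate
10 | methyl 3-(3-iodo-5,7-dimethoxy-4-oxo-4H-chromen-6-yl)propanoate | COC(=O)CCc1c(OC)cc2occ(I)c(=O)c2c1OC | intermediate
11 | 5-bromo-2-hydroxy-4-methoxybenzaldehyde | COc1cc(O)c(C=O)cc1Br | starting material
12 | ethyl (triphenylphosphoranylidene)acetate | CCOC(=O)C=P(c1ccccc1)(c1ccccc1)c1ccccc1 | starting material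
13 | ethyl (E)-3-(5-bromo-2-hydroxy-4-methoxyphenyl)prop-2-enoate (drawn as the main E isomer, not isolated) | CCOC(=O)/C=C/c1cc(Br)c(OC)cc1O | intermediate
14 | 6-bromo-7-methoxy-2H-chromen-2-one | COc1cc2oc(=O)ccc2cc1Br | intermediate
15 | bis(pinacolato)diboron | CC1(C)OB(OC1(C)C)B1OC(C)(C)C(C)(C)O1 | starting material
16 | 7-methoxy-6-(4,4,5,5-tetramethyl-1,3,2-dioxaborolan-2-yl)-2H-chromen-2-one | COc1cc2oc(=O)ccc2cc1B1OC(C)(C)C(C)(C)O1 | intermediate
17 | methyl 3-[5,7-dimethoxy-3-(7-methoxy-2-oxo-2H-chromen-6-yl)-4-oxo-4H-chromen-6-yl]propanoate | COC(=O)CCc1c(OC)cc2occ(-c3cc4ccc(=O)oc4cc3OC)c(=O)c2c1OC | intermediate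
18 | methyl 3-[5,7-dihydroxy-3-(7-hydroxy-2-oxo-2H-chromen-6-yl)-4-oxo-4H-chromen-6-yl]propanoate (trihydroxy methyl ester, not isolated) | COC(=O)CCc1c(O)cc2occ(-c3cc4ccc(=O)oc4cc3O)c(=O)c2c1O | intermediate
19 | 5-hydroxy-7-(7-hydroxy-2-oxo-2H-chromen-6-yl)-3,4-dihydro-2H,6H-pyrano[3,2-g]chromene-2,6-dione (5,2'-dihydroxyisoflavone with a dihydropyran-2-one across C6/O7 and a pyran-2-one across C5'/O4') | O=C1CCc2c(O1)cc1occ(-c3cc4ccc(=O)oc4cc3O)c(=O)c1c2O | intermediate
20 | 3,4-dihydro-2H-pyran | C1=COCCC1 | starting material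
21 | 5-hydroxy-7-[2-oxo-7-(oxan-2-yloxy)-2H-chromen-6-yl]-3,4-dihydro-2H,6H-pyrano[3,2-g]chromene-2,6-dione (2'-O-tetrahydropyranyl ether of 19, racemic at the acetal carbon) | O=C1CCc2c(O1)cc1occ(-c3cc4ccc(=O)oc4cc3OC3CCCCO3)c(=O)c1c2O | intermediate
22 | methylmagnesium bromide | C[Mg]Br | starting material
23 | 5,7-dihydroxy-6-(3-hydroxy-3-methylbutyl)-3-[2-oxo-7-(oxan-2-yloxy)-2H-chromen-6-yl]-4H-chromen-4-one (ring A carbinol coumarin, racemic at the acetal carbon, not isolated) | CC(C)(O)CCc1c(O)cc2occ(-c3cc4ccc(=O)oc4cc3OC3CCCCO3)c(=O)c2c1O | intermediate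
24 | 5,7-dihydroxy-3-{4-hydroxy-5-[(Z)-3-hydroxy-3-methylbut-1-en-1-yl]-2-(oxan-2-yloxy)phenyl}-6-(3-hydroxy-3-methylbutyl)-4H-chromen-4-one (racemic at the acetal carbon) | CC(C)(O)CCc1c(O)cc2occ(-c3cc(/C=C\C(C)(C)O)c(O)cc3OC3CCCCO3)c(=O)c2c1O | intermediate
25 | 5,7-dihydroxy-6-(3-hydroxy-3-methylbutyl)-3-(7-hydroxy-2,2-dimethyl-2H-chromen-6-yl)-4H-chromen-4-one (CNP0113306.0) | CC(C)(O)CCc1c(O)cc2occ(-c3cc4c(cc3O)OC(C)(C)C=C4)c(=O)c2c1O | target

**Step count and risk**

Total step count: 11. Longest linear sequence: 9 steps (steps 1, 2, 3, 4, 7, 8, 9, 10, 11); steps 5 and 6 form the ring B branch.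

Steps most likely to fail:

1. Step 10. The organometallic reagent may attack the pyranone of ring C, add in conjugate fashion to the coumarin, or stall at a ketone stage if the polyphenoxide salts precipitate. The fallback moves the coumarin-to-chromene conversion to the fragment stage, where no chromone is present, so that the late addition only has to open the saturated lactone. It sets out from compounds 10 and 14 and comes back at target 25.
   - BBr3 in CH2Cl2, followed by the acid treatment of step 8, would convert 10 into 5-hydroxy-7-iodo-3,4-dihydro-2H,6H-pyrano[3,2-g]chromene-2,6-dione F1.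
   - MeMgBr with CeCl3 in THF would open 14 to 4-bromo-2-[(Z)-3-hydroxy-3-methylbut-1-en-1-yl]-5-methoxyphenol F2.
   - Pyridinium p-toluenesulfonate would close F2 to 6-bromo-7-methoxy-2,2-dimethyl-2H-chromene F3.
   - NaSEt in DMF at 120 °C would remove the O-methyl group by SN2 attack and give 6-bromo-2,2-dimethyl-2H-chromen-7-ol F4.
   - Miyaura borylation (B2pin2, PdCl2(dppf), KOAc) would give 2,2-dimethyl-6-(4,4,5,5-tetramethyl-1,3,2-dioxaborolan-2-yl)-2H-chromen-7-ol F5.
   - Suzuki coupling of F1 with F5 under anhydrous conditions that keep the lactone closed (PdCl2(dppf), CsF, 1,4-dioxane) would give 5-hydroxy-7-(7-hydroxy-2,2-dimethyl-2H-chromen-6-yl)-3,4-dihydro-2H,6H-pyrano[3,2-g]chromene-2,6-dione F6.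
   - MeMgBr with CeCl3 at −78 °C would then add twice to the ring A lactone of F6 and give 25 directly.

2. Step 7. The electron-poor, ortho-alkoxy boronate may protodeboronate, or the iodochromone may be opened by base before transmetalation. The fallback builds the isoflavone through a deoxybenzoin in which O2' stays methylated. It sets out from compounds 14 and 4 and comes back at compound 17.
   - Palladium-catalysed coupling of 14 with commercial (2-tert-butoxy-2-oxoethyl)zinc bromide (Pd2(dba)3, XPhos, THF, 65 °C) would give tert-butyl 2-(7-methoxy-2-oxo-2H-chromen-6-yl)acetate F7.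
   - Trifluoroacetic acid in CH2Cl2 would free 2-(7-methoxy-2-oxo-2H-chromen-6-yl)acetic acid F8.
   - BF3·OEt2 at 85 °C would acylate phenol 4 with F8 at its only open position type to give methyl 3-{4-hydroxy-2,6-dimethoxy-3-[(7-methoxy-2-oxo-2H-chromen-6-yl)acetyl]phenyl}propanoate F9.
   - Heating F9 with N,N-dimethylformamide dimethyl acetal 7 would insert C2 and close the pyranone to give 17.

3. Step 9. Acetal formation on the sparingly soluble diphenol may be slow or unselective, and the aryl acetal may be lost on purification. The fallback uses a base-mediated silylation and a fluoride deprotection instead. It sets out from compound 19 and comes back at target 25.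
   - Chlorotriisopropylsilane and imidazole in DMF would silylate only the acidic, unchelated 2'-OH and give 5-hydroxy-7-{2-oxo-7-[tri(propan-2-yl)silyloxy]-2H-chromen-6-yl}-3,4-dihydro-2H,6H-pyrano[3,2-g]chromene-2,6-dione F10.
   - The conditions of step 10 would give 5,7-dihydroxy-3-{4-hydroxy-5-[(Z)-3-hydroxy-3-methylbut-1-en-1-yl]-2-[tri(propan-2-yl)silyloxy]phenyl}-6-(3-hydroxy-3-methylbutyl)-4H-chromen-4-one F11.
   - Pyridinium p-toluenesulfonate in CH2Cl2 would close the chromene to 5,7-dihydroxy-6-(3-hydroxy-3-methylbutyl)-3-{2,2-dimethyl-7-[tri(propan-2-yl)silyloxy]-2H-chromen-6-yl}-4H-chromen-4-one F12.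
   - Tetrabutylammonium fluoride buffered with acetic acid in THF at 0 °C would remove the silyl group and give 25.

**Further compounds**

F1 | step 10 | 5-hydroxy-7-iodo-3,4-dihydro-2H,6H-pyrano[3,2-g]chromene-2,6-dione | O=C1CCc2c(O1)cc1occ(I)c(=O)c1c2O
F2 | step 10 | 4-bromo-2-[(Z)-3-hydroxy-3-methylbut-1-en-1-yl]-5-methoxyphenol | COc1cc(O)c(/C=C\C(C)(C)O)cc1Br
F3 | step 10 | 6-bromo-7-methoxy-2,2-dimethyl-2H-chromene | COc1cc2OC(C)(C)C=Cc2cc1Br
F4 | step 10 | 6-bromo-2,2-dimethyl-2H-chromen-7-ol | Oc1cc2OC(C)(C)C=Cc2cc1Br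
F5 | step 10 | 2,2-dimethyl-6-(4,4,5,5-tetramethyl-1,3,2-dioxaborolan-2-yl)-2H-chromen-7-ol | Oc1cc2OC(C)(C)C=Cc2cc1B1OC(C)(C)C(C)(C)O1
F6 | step 10 | 5-hydroxy-7-(7-hydroxy-2,2-dimethyl-2H-chromen-6-yl)-3,4-dihydro-2H,6H-pyrano[3,2-g]chromene-2,6-dione | O=C1CCc2c(O1)cc1occ(-c3cc4c(cc3O)OC(C)(C)C=C4)c(=O)c1c2O
F7 | step 7 | tert-butyl 2-(7-methoxy-2-oxo-2H-chromen-6-yl)acetate | COc1cc2oc(=O)ccc2cc1CC(=O)OC(C)(C)C
F8 | step 7 | 2-(7-methoxy-2-oxo-2H-chromen-6-yl)acetic acid | COc1cc2oc(=O)ccc2cc1CC(=O)O
F9 | step 7 | methyl 3-{4-hydroxy-2,6-dimethoxy-3-[(7-methoxy-2-oxo-2H-chromen-6-yl)acetyl]phenyl}propanoate | COC(=O)CCc1c(OC)cc(O)c(C(=O)Cc2cc3ccc(=O)oc3cc2OC)c1OC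
F10 | step 9 | 5-hydroxy-7-{2-oxo-7-[tri(propan-2-yl)silyloxy]-2H-chromen-6-yl}-3,4-dihydro-2H,6H-pyrano[3,2-g]chromene-2,6-dione | O=C1CCc2c(O1)cc1occ(-c3cc4ccc(=O)oc4cc3O[Si](C(C)C)(C(C)C)C(C)C)c(=O)c1c2O
F11 | step 9 | 5,7-dihydroxy-3-{4-hydroxy-5-[(Z)-3-hydroxy-3-methylbut-1-en-1-yl]-2-[tri(propan-2-yl)silyloxy]phenyl}-6-(3-hydroxy-3-methylbutyl)-4H-chromen-4-one | CC(C)(O)CCc1c(O)cc2occ(-c3cc(/C=C\C(C)(C)O)c(O)cc3O[Si](C(C)C)(C(C)C)C(C)C)c(=O)c2c1O
F12 | step 9 | 5,7-dihydroxy-6-(3-hydroxy-3-methylbutyl)-3-{2,2-dimethyl-7-[tri(propan-2-yl)silyloxy]-2H-chromen-6-yl}-4H-chromen-4-one | CC(C)(O)CCc1c(O)cc2occ(-c3cc4c(cc3O[Si](C(C)C)(C(C)C)C(C)C)OC(C)(C)C=C4)c(=O)c2c1O
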